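**Retrosynthetic overview**

1. Last bond: the C(sp3)–C(sp2) bond between the CH2CH2 arm on the ring and the side-chain alkenyl carbon, made by visible-light photoredox/nickel coupling of an alkyl bis(catecholato)silicate with an (E)-alkenyl iodide; no protecting groups remain at that stage.
2. The silicate comes from a cis-fused 1-oxa-2-silacyclohexane. Its silicon first acts as a tether that delivers the two-carbon arm to the quaternary carbon on the face of the tertiary oxygen (new HAT-initiated radical cyclisation), then as the photo-oxidisable handle.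
3. The carbocycle is bought: (1S,2S,4R)-limonene-1,2-diol supplies the tertiary carbinol; its C4 centre steers a trans alkylation with 3-iodopropyl tetradecanoate and is then turned into the enal (epoxide → aldehyde → desaturation).
4. Side chain: methyl (R)-glycidate supplies the carbinol; two syn-carboaluminations set both E-trisubstituted alkenes.
5. Ring order: cyclohexane (bought) → temporary oxasilinane ring (closed in step 7, opened again in the last step).

Assumption: 6-methylhept-5-en-1-yne is taken as purchasable; oxirane-bearing intermediates are carried as about 1:1 mixtures at the oxirane carbon, which later becomes sp2.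

**Route**

Step 1
Reactants: 1 (1S,2S,4R)-1-methyl-4-(prop-1-en-2-yl)cyclohexane-1,2-diol
Product: 2 (1S,2S,4R)-1-methyl-4-(2-methyloxiran-2-yl)cyclohexane-1,2-diol
Conditions: mCPBA (1.1 equiv), NaHCO3, CH2Cl2, 0 °C
Reagents that add atoms: mCPBA OOC(=O)c1cccc(Cl)c1
Why: Prilezhaev epoxidation of the only alkene masks the isopropenyl group against the later hydrogen-atom-transfer step and prepares it for the aldehyde; the new oxirane centre is inconsequential.

Step 2
Reactants: 2 (1S,2S,4R)-1-methyl-4-(2-methyloxiran-2-yl)cyclohexane-1,2-diol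
Product: 3 (2S,5R)-2-hydroxy-2-methyl-5-(2-methyloxiran-2-yl)cyclohexan-1-one
Conditions: IBX (1.5 equiv), DMSO, rt
Reagents that add atoms: none
Why: IBX oxidation of the secondary alcohol of a 1,2-diol gives the α-ketol without C–C cleavage and leaves the bought tertiary carbinol untouched.

Step 3
Reactants: 4 3-iodopropan-1-ol; 5 tetradecanoyl chloride
Product: 6 3-iodopropyl tetradecanoate
Conditions: pyridine (1.2 equiv), CH2Cl2, 0 °C → rt
Reagents that add atoms: none
Why: Simple acylation of a primary alcohol by an acid chloride installs the myristate before any step that would require a protecting group.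

Step 4
Reactants: 3 (2S,5R)-2-hydroxy-2-methyl-5-(2-methyloxiran-2-yl)cyclohexan-1-one; 6 3-iodopropyl tetradecanoate
Product: 7 3-[(1S,3S,6R)-3-hydroxy-3-methyl-6-(2-methyloxiran-2-yl)-2-oxocyclohexyl]propyl tetradecanoate
Conditions: LiN(iPr)2 (2.1 equiv), THF, −78 °C; then DMPU, 6 (1.3 equiv), −78 → −20 °C
Reagents that add atoms: none
Why: Enolate alkylation of the alkoxide–enolate dianion, which can only form toward the CH2 (the other α-carbon is quaternary), occurs anti to the adjacent oxiranyl-bearing stereocentre to give the trans (also thermodynamic) epimer, as in C6 alkylations of carvone.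

Step 5
Reactants: 7 3-[(1S,3S,6R)-3-hydroxy-3-methyl-6-(2-methyloxiran-2-yl)-2-oxocyclohexyl]propyl tetradecanoate
Product: 8 3-[(1S,3S,6R)-3-hydroxy-3-methyl-2-methylidene-6-(2-methyloxiran-2-yl)cyclohexyl]propyl tetradecanoate
Conditions: Ph3PCH3Br (3.3 equiv), KN(SiMe3)2 (3.0 equiv), THF, 0 °C; then 7, 0 → 50 °C
Reagents that add atoms: methyltriphenylphosphonium bromide C[P+](c1ccccc1)(c1ccccc1)c1ccccc1.[Br-]
Why: Wittig methylenation with a pre-formed, base-free ylide converts the hindered ketone to the exocyclic alkene while the ester and oxirane are inert to the ylide.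

Step 6
Reactants: 8 3-[(1S,3S,6R)-3-hydroxy-3-methyl-2-methylidene-6-(2-methyloxiran-2-yl)cyclohexyl]propyl tetradecanoate; 9 trichloro(vinyl)silane
Product: 11 3-[(1S,3S,6R)-3-{[diethoxy(vinyl)silyl]oxy}-3-methyl-2-methylidene-6-(2-methyloxiran-2-yl)cyclohexyl]propyl tetradecanoate, via dichlorosilyl ether 10 (not isolated)
Conditions: 9 (1.2 equiv), Et3N (5 equiv), CH2Cl2, −40 → 0 °C; then EtOH (6 equiv), 0 °C; filtration through Et3N-deactivated silica
Reagents that add atoms: ethanol CCO
Why: O-silylation of the tertiary allylic alcohol by the trichlorosilane followed by ethanolysis of the two remaining Si–Cl bonds installs a vinylsilyl tether whose silicon keeps three exchangeable oxygens for later silicate formation.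

Step 7
Reactants: 11 3-[(1S,3S,6R)-3-{[diethoxy(vinyl)silyl]oxy}-3-methyl-2-methylidene-6-(2-methyloxiran-2-yl)cyclohexyl]propyl tetradecanoate
Product: 12 3-[(4aR,5S,6R,8aS)-2,2-diethoxy-4a,8a-dimethyl-6-(2-methyloxiran-2-yl)octahydro-2H-1,2-benzoxasilin-5-yl]propyl tetradecanoate
Conditions: Mn(dpm)3 (15 mol %; dpm = 2,2,6,6-tetramethylheptane-3,5-dionate), Ph(iPrO)SiH2 (2 equiv, syringe pump), tBuOOH (1.5 equiv, anhydrous), degassed hexane/CH2Cl2, 0.01 M, rt
Reagents that add atoms: none
Why: Proposed new method: hydrogen-atom transfer from a manganese hydride to the 1,1-disubstituted alkene gives the tertiary ring radical (the former CH2 becomes the methyl), which closes 6-endo on the tethered vinylsilane (or 5-exo followed by the known 1,2-silyl ring enlargement) so the new C–CH2 bond must form on the face of the tertiary oxygen (cis-fused ring, quaternary centre R), and the resulting radical takes a second hydrogen atom; the closest known reactions are tin-hydride cyclisations of vinylsilyl ethers and MHAT-initiated reductive radical cyclisations of dienes.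

Step 8
Reactants: 12 3-[(4aR,5S,6R,8aS)-2,2-diethoxy-4a,8a-dimethyl-6-(2-methyloxiran-2-yl)octahydro-2H-1,2-benzoxasilin-5-yl]propyl tetradecanoate
Product: 13 3-[(4aR,5S,6R,8aS)-2,2-diethoxy-4a,8a-dimethyl-6-(1-oxopropan-2-yl)octahydro-2H-1,2-benzoxasilin-5-yl]propyl tetradecanoate
Conditions: ZnBr2 (20 mol %), toluene, 60 °C
Reagents that add atoms: none
Why: Meinwald rearrangement of the 2,2-disubstituted oxirane (tertiary C–O ionisation, 1,2-hydride shift) gives the α-methyl aldehyde, the same change known for limonene 8,9-oxide.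

Step 9
Reactants: 13 3-[(4aR,5S,6R,8aS)-2,2-diethoxy-4a,8a-dimethyl-6-(1-oxopropan-2-yl)octahydro-2H-1,2-benzoxasilin-5-yl]propyl tetradecanoate
Product: 14 3-[(4aR,5S,6Z,8aS)-2,2-diethoxy-4a,8a-dimethyl-6-(1-oxopropan-2-ylidene)octahydro-2H-1,2-benzoxasilin-5-yl]propyl tetradecanoate
Conditions: IBX (2.5 equiv), DMSO, 70 °C
Reagents that add atoms: none
Why: IBX α,β-dehydrogenation of the aldehyde removes the ring C–H in preference to a methyl C–H (as 2-methylcyclohexanone gives 2-methylcyclohexenone), and the tetrasubstituted enal is expected to settle with the formyl group syn to the substituted ring CH, where allylic strain is least.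

Step 10
Reactants: 15 6-methylhept-5-en-1-yne
Product: 17 (E)-1-iodo-2,6-dimethylhepta-1,5-diene, via alkenylalane 16 (not isolated)
Conditions: Me3Al (2 equiv), Cp2ZrCl2 (20 mol %), CH2Cl2, 0 °C → rt; then iodine, THF, −30 °C
Reagents that add atoms: trimethylaluminium C[Al](C)C; iodine [I][I]
Why: Negishi zirconium-catalysed syn-carboalumination places methyl and aluminium cis, and iodinolysis with retention gives the E-alkenyl iodide.

Step 11
Reactants: 17 (E)-1-iodo-2,6-dimethylhepta-1,5-diene; 18 methyl (R)-glycidate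
Product: 21 methyl (2R,4E)-2-hydroxy-5,9-dimethyldeca-4,8-dienoate, via alkenyllithium 19 (not isolated), via alkenylmagnesium bromide 20 (not isolated)
Conditions: tBuLi (2.0 equiv), Et2O, −78 °C; MgBr2·OEt2; then CuBr·SMe2 (10 mol %), 18, THF, −78 → −30 °C
Reagents that add atoms: none
Why: Stereoretentive lithium–iodine exchange, transmetalation and copper-catalysed SN2 opening of the glycidate at its CH2 leave the bought (R) carbinol centre untouched.

Step 12
Reactants: 21 methyl (2R,4E)-2-hydroxy-5,9-dimethyldeca-4,8-dienoate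
Product: 22 methyl (2R,4E)-5,9-dimethyl-2-[(triethylsilyl)oxy]deca-4,8-dienoate
Conditions: Et3SiCl (1.2 equiv), imidazole, CH2Cl2, 0 °C → rt
Reagents that add atoms: chlorotriethylsilane CC[Si](Cl)(CC)CC
Why: Silylation of the secondary alcohol lets the ester be reduced to a configurationally stable α-silyloxy aldehyde.

Step 13
Reactants: 22 methyl (2R,4E)-5,9-dimethyl-2-[(triethylsilyl)oxy]deca-4,8-dienoate
Product: 25 (3R,5E)-6,10-dimethylundeca-5,9-dien-1-yn-3-ol, via silyloxy aldehyde 23 (not isolated), via silyloxy alkyne 24 (not isolated)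
Conditions: iBu2AlH (1.1 equiv), CH2Cl2, −78 °C; then MeOH, K2CO3, dimethyl (1-diazo-2-oxopropyl)phosphonate, −78 °C → rt; then 1 M HCl, THF, rt
Reagents that add atoms: dimethyl (1-diazo-2-oxopropyl)phosphonate COP(=O)(OC)C(=[N+]=[N-])C(C)=O
Why: One-pot partial reduction and Seyferth–Gilbert homologation (Ohira–Bestmann reagent) turns the ester into the terminal alkyne, and the acidic work-up removes the triethylsilyl group.

Step 14
Reactants: 25 (3R,5E)-6,10-dimethylundeca-5,9-dien-1-yn-3-ol
Product: 27 (1E,3R,5E)-1-iodo-2,6,10-trimethylundeca-1,5,9-trien-3-ol, via alkenylalane 26 (not isolated)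
Conditions: Me3Al (3.5 equiv), Cp2ZrCl2 (0.3 equiv), CH2Cl2, rt; then iodine, THF, −30 °C; dilute HCl work-up
Reagents that add atoms: trimethylaluminium C[Al](C)C; iodine [I][I]
Why: Negishi syn-carboalumination of the propargylic aluminium alkoxide followed by iodinolysis gives the E-alkenyl iodide with methyl on the carbinol-bearing carbon, and the trisubstituted alkenes do not react.

Step 15
Reactants: 14 3-[(4aR,5S,6Z,8aS)-2,2-diethoxy-4a,8a-dimethyl-6-(1-oxopropan-2-ylidene)octahydro-2H-1,2-benzoxasilin-5-yl]propyl tetradecanoate; 27 (1E,3R,5E)-1-iodo-2,6,10-trimethylundeca-1,5,9-trien-3-ol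
Product: 29 3-[(1S,2R,3S,6Z)-3-hydroxy-2-[(3E,5R,7E)-5-hydroxy-4,8,12-trimethyltrideca-3,7,11-trien-1-yl]-2,3-dimethyl-6-(1-oxopropan-2-ylidene)cyclohexyl]propyl tetradecanoate, via triethylammonium silicate 28 (not isolated)
Conditions: catechol (2.0 equiv), Et3N (1.05 equiv), DMF, 40 °C, 3 h; then 27 (1.2 equiv), Ru(bpy)3(PF6)2 (2 mol %), NiCl2·dme (5 mol %), dtbbpy (5 mol %), 450 nm LEDs, degassed, rt
Reagents that add atoms: none
Why: Catechol opens the oxasilinane to the bis(catecholato)silicate and frees the tertiary alcohol, the excited ruthenium complex oxidises the silicate to the primary alkyl radical, and nickel joins it to the alkenyl iodide with retention of alkene geometry (photoredox/nickel dual-catalytic C(sp3)–C(sp2) cross-coupling of alkyl silicates with alkenyl halides).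

**Compound list**

1 | (1S,2S,4R)-1-methyl-4-(prop-1-en-2-yl)cyclohexane-1,2-diol, (+)-limonene-1,2-diol | C1[C@H](C(C)=C)CC[C@](C)(O)[C@H]1O | starting material
2 | (1S,2S,4R)-1-methyl-4-(2-methyloxiran-2-yl)cyclohexane-1,2-diol | C1[C@H](C2(C)CO2)CC[C@](C)(O)[C@H]1O | intermediate
3 | (2S,5R)-2-hydroxy-2-methyl-5-(2-methyloxiran-2-yl)cyclohexan-1-one | C1[C@H](C2(C)CO2)CC[C@](C)(O)C1=O | intermediate
4 | 3-iodopropan-1-ol | OCCCI | starting material
5 | tetradecanoyl chloride | CCCCCCCCCCCCCC(=O)Cl | starting material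
6 | 3-iodopropyl tetradecanoate | CCCCCCCCCCCCCC(=O)OCCCI | intermediate
7 | 3-[(1S,3S,6R)-3-hydroxy-3-methyl-6-(2-methyloxiran-2-yl)-2-oxocyclohexyl]propyl tetradecanoate | CCCCCCCCCCCCCC(=O)OCCC[C@H]1[C@H](C2(C)CO2)CC[C@](C)(O)C1=O | intermediate
8 | 3-[(1S,3S,6R)-3-hydroxy-3-methyl-2-methylidene-6-(2-methyloxiran-2-yl)cyclohexyl]propyl tetradecanoate | CCCCCCCCCCCCCC(=O)OCCC[C@H]1[C@H](C2(C)CO2)CC[C@](C)(O)C1=C | intermediate
9 | trichloro(vinyl)silane | C=C[Si](Cl)(Cl)Cl | starting material
10 | dichloro(vinyl)silyl ether of 8 | CCCCCCCCCCCCCC(=O)OCCC[C@H]1[C@H](C2(C)CO2)CC[C@](C)(O[Si](Cl)(Cl)C=C)C1=C | intermediate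
11 | 3-[(1S,3S,6R)-3-{[diethoxy(vinyl)silyl]oxy}-3-methyl-2-methylidene-6-(2-methyloxiran-2-yl)cyclohexyl]propyl tetradecanoate | CCCCCCCCCCCCCC(=O)OCCC[C@H]1[C@H](C2(C)CO2)CC[C@](C)(O[Si](OCC)(OCC)C=C)C1=C | intermediate
12 | 3-[(4aR,5S,6R,8aS)-2,2-diethoxy-4a,8a-dimethyl-6-(2-methyloxiran-2-yl)octahydro-2H-1,2-benzoxasilin-5-yl]propyl tetradecanoate (cis-fused) | CCCCCCCCCCCCCC(=O)OCCC[C@H]1[C@H](C3(C)CO3)CC[C@]2(C)O[Si](OCC)(OCC)CC[C@]12C | intermediate
13 | 3-[(4aR,5S,6R,8aS)-2,2-diethoxy-4a,8a-dimethyl-6-(1-oxopropan-2-yl)octahydro-2H-1,2-benzoxasilin-5-yl]propyl tetradecanoate (epimers at the aldehyde α-carbon) | CCCCCCCCCCCCCC(=O)OCCC[C@H]1[C@H](C(C)C=O)CC[C@]2(C)O[Si](OCC)(OCC)CC[C@]12C | intermediate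
14 | 3-[(4aR,5S,6Z,8aS)-2,2-diethoxy-4a,8a-dimethyl-6-(1-oxopropan-2-ylidene)octahydro-2H-1,2-benzoxasilin-5-yl]propyl tetradecanoate | CCCCCCCCCCCCCC(=O)OCCC[C@H]1/C(=C(/C)C=O)CC[C@]2(C)O[Si](OCC)(OCC)CC[C@]12C | intermediate
15 | 6-methylhept-5-en-1-yne | C#CCCC=C(C)C | starting material
16 | [(E)-2,6-dimethylhepta-1,5-dien-1-yl]dimethylalane | C[Al](C)/C=C(\C)CCC=C(C)C | intermediate
17 | (E)-1-iodo-2,6-dimethylhepta-1,5-diene | I/C=C(\C)CCC=C(C)C | intermediate
18 | methyl (R)-glycidate, methyl (2R)-oxirane-2-carboxylate | COC(=O)[C@H]1CO1 | starting material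
19 | [(E)-2,6-dimethylhepta-1,5-dien-1-yl]lithium | [Li]/C=C(\C)CCC=C(C)C | intermediate
20 | [(E)-2,6-dimethylhepta-1,5-dien-1-yl]magnesium bromide | Br[Mg]/C=C(\C)CCC=C(C)C | intermediate
21 | methyl (2R,4E)-2-hydroxy-5,9-dimethyldeca-4,8-dienoate | COC(=O)[C@H](O)C/C=C(\C)CCC=C(C)C | intermediate
22 | methyl (2R,4E)-5,9-dimethyl-2-[(triethylsilyl)oxy]deca-4,8-dienoate | COC(=O)[C@H](O[Si](CC)(CC)CC)C/C=C(\C)CCC=C(C)C | intermediate
23 | (2R,4E)-5,9-dimethyl-2-[(triethylsilyl)oxy]deca-4,8-dienal | O=C[C@H](O[Si](CC)(CC)CC)C/C=C(\C)CCC=C(C)C | intermediate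
24 | triethyl{[(3R,5E)-6,10-dimethylundeca-5,9-dien-1-yn-3-yl]oxy}silane | C#C[C@H](O[Si](CC)(CC)CC)C/C=C(\C)CCC=C(C)C | intermediate
25 | (3R,5E)-6,10-dimethylundeca-5,9-dien-1-yn-3-ol | C#C[C@H](O)C/C=C(\C)CCC=C(C)C | intermediate
26 | (1E,3R,5E)-1-(dimethylalumanyl)-2,6,10-trimethylundeca-1,5,9-trien-3-ol dimethylaluminium alkoxide | C[Al](C)/C=C(\C)[C@H](O[Al](C)C)C/C=C(\C)CCC=C(C)C | intermediate
27 | (1E,3R,5E)-1-iodo-2,6,10-trimethylundeca-1,5,9-trien-3-ol | I/C=C(\C)[C@H](O)C/C=C(\C)CCC=C(C)C | intermediate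
28 | triethylammonium bis(benzene-1,2-diolato)silicate of the ring-opened hydroxy enal (silicon on the terminal carbon of the two-carbon arm) | CCCCCCCCCCCCCC(=O)OCCC[C@H]1/C(=C(/C)C=O)CC[C@](C)(O)[C@]1(C)CC[Si-]12(Oc3ccccc3O1)Oc1ccccc1O2.CC[NH+](CC)CC | intermediate
29 | 3-[(1S,2R,3S,6Z)-3-hydroxy-2-[(3E,5R,7E)-5-hydroxy-4,8,12-trimethyltrideca-3,7,11-trien-1-yl]-2,3-dimethyl-6-(1-oxopropan-2-ylidene)cyclohexyl]propyl tetradecanoate | CCCCCCCCCCCCCC(=O)OCCC[C@H]1/C(=C(/C)C=O)CC[C@](C)(O)[C@]1(C)CC/C=C(\C)[C@H](O)C/C=C(\C)CCC=C(C)C | target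

**Count and risks**

Total steps: 15. Longest linear sequence: 9 (steps 1, 2, 4, 5, 6, 7, 8, 9, 15); the side-chain branch is 6 steps (10 to 15).

Step 7 (the proposed new cyclisation). The tertiary radical may be reduced before it cyclises, hydrogen-atom transfer may start at the vinylsilane, or 5-exo closure may compete. The fallback sets out from 8 and comes back at 12, using known chemistry only. Cobalt-catalysed Markovnikov hydrochlorination of 8 (Co(BF4)2·6H2O with an achiral salen-type ligand, TsCl, PhSiH3, EtOH) gives the tertiary chloride F1. Silylation as in step 6 gives the tethered chloride F2. Bu3SnH (syringe pump) and AIBN in benzene at 80 °C then generate the same tertiary radical by chlorine abstraction; at low hydride concentration the known vinylsilyl-ether cyclisation gives the six-membered ring, which is 12.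

Step 9 (desaturation to the tetrasubstituted enal). The exo-methylene isomer or the wrong alkene geometry may form. The fallback sets out from 13 and comes back at 14. TMSOTf and Et3N convert 13 into the trimethylsilyl enol ether F3, and Saegusa–Ito oxidation with Pd(OAc)2 in MeCN gives 14; reversible palladium hydride re-addition funnels the product to the conjugated, more substituted alkene.

Step 15 (final photoredox/nickel coupling beside a free enal). The primary radical could add to the enal, or the aldehyde could interfere with the excited catalyst. The fallback sets out from 14 and comes back at 29. NaBH4 with CeCl3·7H2O in EtOH at −20 °C reduces 14 to the allylic alcohol F4. Catechol and Et3N give its silicate F5, which is coupled with 27 under the same dual catalysis to the triol F6. TEMPO (cat.) with PhI(OAc)2 then oxidises only the primary allylic alcohol and gives 29.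

**Further compounds**

F1 | step 7 | 3-[(1S,3S,6R)-2-chloro-3-hydroxy-2,3-dimethyl-6-(2-methyloxiran-2-yl)cyclohexyl]propyl tetradecanoate (epimers at the C–Cl carbon) | CCCCCCCCCCCCCC(=O)OCCC[C@H]1[C@H](C2(C)CO2)CC[C@](C)(O)C1(C)Cl
F2 | step 7 | diethoxy(vinyl)silyl ether of F1 | CCCCCCCCCCCCCC(=O)OCCC[C@H]1[C@H](C2(C)CO2)CC[C@](C)(O[Si](OCC)(OCC)C=C)C1(C)Cl
F3 | step 9 | 3-[(4aR,5S,6R,8aS)-2,2-diethoxy-4a,8a-dimethyl-6-{1-[(trimethylsilyl)oxy]prop-1-en-2-yl}octahydro-2H-1,2-benzoxasilin-5-yl]propyl tetradecanoate | CCCCCCCCCCCCCC(=O)OCCC[C@H]1[C@H](C(C)=CO[Si](C)(C)C)CC[C@]2(C)O[Si](OCC)(OCC)CC[C@]12C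
F4 | step 15 | 3-[(4aR,5S,6Z,8aS)-2,2-diethoxy-6-(1-hydroxypropan-2-ylidene)-4a,8a-dimethyloctahydro-2H-1,2-benzoxasilin-5-yl]propyl tetradecanoate | CCCCCCCCCCCCCC(=O)OCCC[C@H]1/C(=C(/C)CO)CC[C@]2(C)O[Si](OCC)(OCC)CC[C@]12C
F5 | step 15 | triethylammonium bis(benzene-1,2-diolato)silicate of ring-opened F4 | CCCCCCCCCCCCCC(=O)OCCC[C@H]1/C(=C(/C)CO)CC[C@](C)(O)[C@]1(C)CC[Si-]12(Oc3ccccc3O1)Oc1ccccc1O2.CC[NH+](CC)CC
F6 | step 15 | 3-[(1S,2R,3S,6Z)-3-hydroxy-2-[(3E,5R,7E)-5-hydroxy-4,8,12-trimethyltrideca-3,7,11-trien-1-yl]-6-(1-hydroxypropan-2-ylidene)-2,3-dimethylcyclohexyl]propyl tetradecanoate | CCCCCCCCCCCCCC(=O)OCCC[C@H]1/C(=C(/C)CO)CC[C@](C)(O)[C@]1(C)CC/C=C(\C)[C@H](O)C/C=C(\C)CCC=C(C)C
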